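(The data come from a simulation on assumed constants, noise included.)

The pitfall is to read a yield off the limiting reagent. You see a south flask with partner as the smaller charge and you expect 66.7% of its starting material to turn. Here is what the flasks hold and what is asked.

| flask | starting material | partner | free catalyst | time |
|---|---|---|---|---|
| south-west | 120 mM | 240 mM | 2.40 mM |  |
| south-east | 48.0 mM | 168 mM | 2.40 mM |  |
| north-west | 120 mM | 240 mM | 4.80 mM |  |
| west | 180 mM | 240 mM | 2.40 mM |  |
| south | 360 mM | 240 mM | 2.40 mM | 130 min |

- south-west run (time / min: [target] / mM): 5.2: 5.0; 8.2: 7.0; 13: 11.3; 21: 15.2; 33: 20.0; 52: 26.4; 82: 30.7; 130: 34.7
- south-east run (time / min: [target] / mM): 5.2: 2.9; 8.2: 4.9; 13: 7.3; 21: 9.4; 33: 9.4; 52: 15.8; 82: 14.2; 130: 17.2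
- north-west run (time / min: [target] / mM): 5.2: 18.7; 8.2: 28.8; 13: 39.3; 21: 56.8; 33: 72.6; 52: 85.6; 82: 91.6; 130: 91.8
- west run (time / min: [target] / mM): 5.2: 5.1; 8.2: 8.8; 13: 9.9; 21: 15.8; 33: 19.3; 52: 29.2; 82: 34.3; 130: 39.6

(standard deviation of a reading: 1 mM)

- Overall: starting material + partner -> target, with free catalyst as catalyst.
- Constant volume, constant temperature.
- The analysis sees a species whether free or bound.
- "The second partner" is partner.
- An order is taken over about fifteen percent of the charge, up and down.

- the power of [partner] that the first rate follows, about the charge of the south-west run; measure it at two percent of starting material made into target
- the power of [starting material] that the first rate follows, about the charge of the south-west run; measure it at two percent of starting material made into target (one fixed amount of target, the same in the runs compared)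
- target in the south run at 130 min, as a share of the starting material charged
- which of these the readings show (the substrate is lost by itself / the catalyst dies by itself / the second partner pairs with itself)

Begin with the south-west run. By its last reading it has made 34.7 mM of target out of 120 mM of starting material, so 205 mM of partner is still there. Yet its rate has dropped steeply, so set a second cap beside the charge. Take the first rate, the late rate, and the lifetime, which is the time for the rate to fall by a factor e:

first rate = 0.962 mM/min

late rate = 0.106 mM/min

lifetime = 40.2 min

first rate × lifetime = 38.6 mM

That product is the reach: the target the catalyst can make if the rate keeps falling this way. It is a reading, and it carries the scatter of a few points. Divide it by the limiting charge to get the coverage. Above one, the bench rule can stand. Below one, the reach is the smaller cap. The south-west coverage is 0.322, so the rule has already failed there.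

The west run, with more starting material, gives:

first rate = 0.981 mM/min

late rate = 0.133 mM/min

lifetime = 44.3 min

reach = 43.4 mM

Your reckoning lends the west reach to the south flask as an estimate, since 1.50 times the starting material of the south-west run raised the reach by less, 1.12 times. Against the 240 mM of partner, that is a coverage of 0.181. Against the 360 mM of starting material, it is a yield of 12.1%.

The forecast says 13%, slightly above your figure, with orders 0.9 in partner and 0.1 in starting material, and its choice is the catalyst dies by itself. Its ground for that choice: “Rates fall far faster than starting material or partner are used”.

The south flask gives 11.2%, which is 40.2 mM of target, and the answer is the catalyst dies by itself.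

free catalyst + starting material ⇌ catalyst-substrate complex, settled at all times (16.70 /M); free catalyst + partner ⇌ catalyst-reagent complex, settled at all times (1.910 /M); catalyst-substrate complex + catalyst-reagent complex → target + 2 free catalyst (2154 /M/min); free catalyst → spent catalyst (0.04008 /min) The orders about the south-west charge are 0.79 in partner and −0.12 in starting material. In the south flask, the target made is 0.168 of the partner charge. Now take the north-west flask, with twice the catalyst. Its first rate is 3.60 mM/min, its late rate 0.0795 mM/min, and its lifetime 23.2 min. Its reach is 83.4 mM, a coverage of 0.695, and its last reading is 91.8 mM.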